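**Assumption:** colpol has no stereocentre, so "single enantiomer" is read as the single (Z)-alkene isomer shown in the SMILES.

## Retrosynthetic overview

1. Colpol comes from its resorcinol bis-MOM ether by acid cleavage (last step).
2. Key bond (ring-A aryl–CH2): photo-Claisen [1,3] O→C shift of a (Z)-allyl aryl ether, through a caged phenoxyl/allyl radical pair.
3. That ether comes from a ring-B aryl Grignard and a (Z)-4-chlorobut-2-enyl aryl ether by Cu-catalysed SN2. The Z-alkene is bought as cis-1,4-dichlorobut-2-ene and is never made or reduced.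
4. The ring-A phenol comes from 3-bromophenol (para-oxidation, then reduction). The ring-B iodide comes from resorcinol (MOM protection, ortho-lithiation/bromination, Ir borylation/iodination).
5. No ring is formed; both benzene rings are bought. Bond order: O–C4 chain, ring B–C4 chain, then ring A–C4 chain.

## Route

**Step 1**
Reactants: 1, 3-bromophenol
Product: 2, 3-bromo-4,4-dimethoxycyclohexa-2,5-dien-1-one
Conditions: PhI(OAc)2 (2.1 equiv), MeOH, 0 °C to rt
Reagents that add atoms: methanol, CO (both OMe groups)
Why: Hypervalent-iodine oxidative dearomatisation; the phenoxenium ion is trapped by MeOH at the free para position, and the first-formed 4-methoxyphenol is oxidised again to the p-quinone monoketal, which fixes the new oxygen next to Br.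

**Step 2**
Reactants: 2, 3-bromo-4,4-dimethoxycyclohexa-2,5-dien-1-one
Product: 3, 3-bromo-4-methoxyphenol
Conditions: Zn dust, AcOH/THF, 0 °C to rt
Reagents that add atoms: none
Why: Reductive aromatisation of a quinone monoketal; electron transfer to the dienone expels one methoxide, driven by aromatisation, and leaves the 4-OMe/1-OH pattern with no O-methylation selectivity problem.

**Step 3**
Reactants: 3, 3-bromo-4-methoxyphenol; 4, (Z)-1,4-dichlorobut-2-ene (4 equiv)
Product: 5, (Z)-2-bromo-4-[(4-chlorobut-2-en-1-yl)oxy]-1-methoxybenzene
Conditions: K2CO3, acetone, 50 °C; excess 4 distilled off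
Reagents that add atoms: none
Why: Williamson O-alkylation (SN2 at a primary allylic chloride) does not touch the alkene, so Z is retained, and the excess dichloride suppresses bis-etherification.

**Step 4**
Reactants: 6, resorcinol
Product: 7, 1,3-bis(methoxymethoxy)benzene
Conditions: MOMCl (2.5 equiv), i-Pr2NEt, CH2Cl2, 0 °C to rt
Reagents that add atoms: chloromethyl methyl ether, COCCl
Why: Standard MOM protection, which also installs two ortho-directing groups for the next step.

**Step 5**
Reactants: 7, 1,3-bis(methoxymethoxy)benzene
Product: 8, 2-bromo-1,3-bis(methoxymethoxy)benzene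
Conditions: n-BuLi, THF, 0 °C; then BrCCl2CCl2Br, –78 °C to rt
Reagents that add atoms: 1,2-dibromotetrachloroethane, BrC(Cl)(Cl)C(Cl)(Cl)Br
Why: Directed ortho-metalation; the C2–H between the two OMOM groups is lithiated selectively, and the electrophilic bromine quench puts Br between the oxygens, which direct bromination of resorcinol does not do.

**Step 6** (one pot; boronate 9 is not isolated)
Reactants: 8, 2-bromo-1,3-bis(methoxymethoxy)benzene
Product: 10, 2-bromo-5-iodo-1,3-bis(methoxymethoxy)benzene, via 9, 2-[4-bromo-3,5-bis(methoxymethoxy)phenyl]-4,4,5,5-tetramethyl-1,3,2-dioxaborolane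
Conditions: [Ir(OMe)(cod)]2 (1.5 mol%), dtbpy, B2pin2, THF, 80 °C; evaporate; then CuI (10 mol%), 1,10-phenanthroline, KI, MeOH/H2O, air, 80 °C
Reagents that add atoms: bis(pinacolato)diboron, CC1(C)OB(OC1(C)C)B1OC(C)(C)C(C)(C)O1 (in 9 only); potassium iodide, [K+].[I-] (iodine in 10)
Why: Sterically controlled Ir-catalysed C–H borylation reaches only C5, the one C–H with no ortho substituent, and Cu-mediated iododeboronation then gives an iodide that can be exchanged in the presence of the hindered aryl bromide.

**Step 7**
Reactants: 10, 2-bromo-5-iodo-1,3-bis(methoxymethoxy)benzene; 5, (Z)-2-bromo-4-[(4-chlorobut-2-en-1-yl)oxy]-1-methoxybenzene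
Product: 11, (Z)-2-bromo-5-[4-(3-bromo-4-methoxyphenoxy)but-2-en-1-yl]-1,3-bis(methoxymethoxy)benzene
Conditions: 10, i-PrMgCl·LiCl (1.05 equiv), THF, –30 °C, 1 h; then Li2CuCl4 (3 mol%), 5 (0.9 equiv), –30 to 0 °C
Reagents that add atoms: none
Why: Chemoselective I/Mg exchange, then Kochi-type Cu-catalysed Grignard allylation under cuprate-favouring conditions (THF, low temperature, high ArMg:Cu ratio), which gives α (SN2) substitution without a π-allyl intermediate that could equilibrate, so the Z-alkene is retained.

**Step 8** (key step)
Reactants: 11, the (Z)-allyl aryl ether from step 7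
Product: 12, (Z)-5-bromo-2-{4-[4-bromo-3,5-bis(methoxymethoxy)phenyl]but-2-en-1-yl}-4-methoxyphenol
Conditions: hν (300 nm, quartz), degassed MeCN, 0.01 M, rt, to about 70% conversion; recovered 11 recycled
Reagents that add atoms: none
Why: Photo-Claisen rearrangement: singlet homolysis of the weak ArO–CH2(allyl) bond gives a caged phenoxyl/allyl radical pair that recombines through the primary allyl terminus at the open ortho carbon (para is blocked by OMe, the other ortho site is flanked by Br), a formal [1,3] shift that gives the linear chain; the allyl radical (rotation barrier about 15 kcal/mol) keeps its Z geometry over the nanosecond cage lifetime.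

**Step 9**
Reactants: 12, the bis-MOM ether from step 8
Product: 13, colpol, (Z)-2-bromo-5-[4-(4-bromo-2-hydroxy-5-methoxyphenyl)but-2-en-1-yl]benzene-1,3-diol
Conditions: 3 M HCl, MeOH/THF, 40 °C
Reagents that add atoms: none
Why: Acid-catalysed acetal (MOM) cleavage; the aryl methyl ether, both aryl bromides and the isolated Z-alkene are stable to dilute acid at this temperature.

## Compound list

1 | 3-bromophenol | Oc1cccc(Br)c1 | starting material
2 | 3-bromo-4,4-dimethoxycyclohexa-2,5-dien-1-one | O=C1C=CC(OC)(OC)C(Br)=C1 | intermediate
3 | 3-bromo-4-methoxyphenol | COc1ccc(O)cc1Br | intermediate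
4 | (Z)-1,4-dichlorobut-2-ene | ClC/C=C\CCl | starting material
5 | (Z)-2-bromo-4-[(4-chlorobut-2-en-1-yl)oxy]-1-methoxybenzene | COc1ccc(OC/C=C\CCl)cc1Br | intermediate
6 | resorcinol | Oc1cccc(O)c1 | starting material
7 | 1,3-bis(methoxymethoxy)benzene | COCOc1cccc(OCOC)c1 | intermediate
8 | 2-bromo-1,3-bis(methoxymethoxy)benzene | COCOc1cccc(OCOC)c1Br | intermediate
9 | 2-[4-bromo-3,5-bis(methoxymethoxy)phenyl]-4,4,5,5-tetramethyl-1,3,2-dioxaborolane | COCOc1cc(B2OC(C)(C)C(C)(C)O2)cc(OCOC)c1Br | intermediate (not isolated)
10 | 2-bromo-5-iodo-1,3-bis(methoxymethoxy)benzene | COCOc1cc(I)cc(OCOC)c1Br | intermediate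
11 | (Z)-2-bromo-5-[4-(3-bromo-4-methoxyphenoxy)but-2-en-1-yl]-1,3-bis(methoxymethoxy)benzene | COc1ccc(OC/C=C\Cc2cc(OCOC)c(Br)c(OCOC)c2)cc1Br | intermediate
12 | (Z)-5-bromo-2-{4-[4-bromo-3,5-bis(methoxymethoxy)phenyl]but-2-en-1-yl}-4-methoxyphenol | COc1cc(C/C=C\Cc2cc(OCOC)c(Br)c(OCOC)c2)c(O)cc1Br | intermediate
13 | colpol | COc1cc(C/C=C\Cc2cc(O)c(Br)c(O)c2)c(O)cc1Br | target

## Step count and risks

Total steps: 9 (step 6 is a one-pot borylation/iododeboronation; 10 if boronate 9 is isolated).
Longest linear sequence: 6 steps (6 → 7 → 8 → 10 → 11 → 12 → 13); the ring-A branch (1 → 2 → 3 → 5) is 3 steps and joins at step 7.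

Steps most likely to fail:

1. **Step 8 (photo-Claisen).** Risks are cage escape back to phenol 3, coupling through the secondary allyl terminus (branched isomer), attack at the Br-flanked ortho carbon, C–Br photolysis or heavy-atom quenching, and secondary photocyclisation of the o-allylphenol. Fallback: drop the O→C shift and make the ring-A aryl–CH2 bond by ion-pair ortho-C-alkylation of the sodium phenoxide of 3 in toluene, using the (Z)-allylic chloride made from the Grignard of 10 and excess 4.
2. **Step 7 (Cu-catalysed aryl Grignard allylation).** Risks are competing SN2' (branched product), attack at the aryloxy terminus, and partial Br/Mg exchange. Fallback: move the coupling from the allylic to a vinylic carbon. Homologate boronate 9 to the benzylboronate (LiCH2Cl, Matteson) and couple it sp3–sp2 with a (Z)-3-iodoallyl ether of 3, then run the same photo-Claisen.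
3. **Step 1 (PIDA para-oxidation of 3-bromophenol).** Risks are ortho-quinone ketal formation and over-oxidation, giving a modest yield. Fallback: build 3 from hydroquinone instead: monomethylation, O-acetylation, bromination ortho to OMe, then methanolysis of the acetate.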